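## The problem

Compound 33 is a germacranolide. Its ten-membered carbocycle (C1–C10) holds a cross-conjugated dienone (C10=C1–C2(=O)–C3=C4, both alkenes Z and trisubstituted, methyl C14 on C10 and C15 on C4), a free hydroxyl on C5, a tiglate on C8, and an α-methylene-γ-butyrolactone (C11–C13, ring oxygen on C6) fused across C6–C7. A synthesis has to close a medium ring against entropy and transannular strain, and it has to make two Z enones with defined geometry and keep them from isomerising. The four contiguous stereocentres (5S,6S,7R,8R) fall into two pairs. C7 and C8 have no neighbour that could control them and need an external chiral element. C5 and C6 can be derived from C7/C8 if the C5–C6 bond is still an alkene when they are set. Several groups rule out rough treatment: the α-methylene lactone is a Michael acceptor, the C5 hydroxyl is γ to the C2 carbonyl across a cis alkene (hemiketal or furan under acid), and C7–H is doubly allylic. A free C8 hydroxyl beside an open C12 ester and the Z C10=C1 enone can lactonise onto C12 or add to C2. The feature that makes the key step possible is that C5 and C6 carry threo oxygens, one of them delivered by the C12 carboxyl. The C5–C6 bond can therefore first exist as a cis alkene between a diene terminus on C4 and a vinyl group on C7, in a ring whose other seven sp2 atoms leave room only for a cis closure.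

## Retrosynthesis

**C6–O bond of the lactone.** Target 33 is opened to the epoxy methyl ester 32. Forward, the C12 ester carbonyl opens a (5S,6R) cis epoxide at C6 with inversion, so one operation gives the lactone, the 6S centre and the free 5S hydroxyl. Making the lactone from a 5,6-diol would require telling two secondary hydroxyls apart. An epoxide does that by geometry, since only C6 can be reached in a five-membered transition state. The forward step has to be mild, because the product is a cis γ-hydroxy enone.

**Tiglate and epoxide oxygen.** Ester 32 comes from epoxy alcohol 29 and tiglic acid 30, and 29 from the triene alcohol 28 by hydroxyl-directed epoxidation. The free C8 hydroxyl is needed exactly once, to steer the oxidant to one face of C5=C6, and is acylated directly afterwards. Alcohol 28 comes from its triethylsilyl ether 27; O8 stays silylated until then because a free hydroxyl at C8 could lactonise onto C12 or form a six-membered hemiketal with C2.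

**C5=C6, the ring-closing cut.** Cyclic triene 27 is cut at C5=C6 to the acyclic trienone 26, which carries a vinyl group on C7 and a diene terminus on C4. Among the ring bonds this is the only one whose formation as an alkene can later be turned into both missing stereocentres and the lactone. A closure at C1–C2 or C2–C3 would have to form a hindered dienone in the macrocyclisation itself. Precursor 26 has two stereocentres and no ring. The forward reaction must engage only the two monosubstituted alkenes and give the cis alkene.

**C2–C3, joining the two enone halves.** Trienone 26 comes by oxidation from carbinol 25, which is cut at C2–C3 into the Z enal 18 and the Z iodo diene 23. This union tolerates the acrylate, so no organolithium or cuprate is needed after the Michael acceptor is in place. Both alkene geometries are carried in from stereodefined fragments. A syn carbocupration of a but-2-ynoate with a vinyl copper reagent would put the vinyl group trans to the carbonyl, the wrong geometry for C3=C4. For that reason 23 is made from prop-2-yn-1-ol 19 by anti-carbomagnesiation and iodination (21), oxidation (22) and methylenation, which places iodine cis to the future C5.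

**C11–C12 and C11=C13, the acrylate.** Enal 18 is traced through alcohol 17 to the PMB ether 16. The acrylate of 16 is cut at C11–C12 to the enol triflate 15, which comes from methyl ketone 13, and 13 from the Weinreb amides 12 and 11. C11 thus enters as an acyl carbon, which allows an aldol construction of C7–C8; C13 and C12 are then added as one-carbon units. The forward sequence asks for a kinetic enolisation away from the epimerisable C7.

**C7–C8, the stereogenic cut.** Weinreb amide 11 comes from the aldol adduct 10, which is cut at C7–C8 into the crotonyl imide 8 (from oxazolidinone 5 and crotonyl chloride 6) and aldehyde 4. The syn relationship of vinyl and hydroxyl along C11–C7–C8–C9 is the native outcome of a boron aldol reaction, and the auxiliary fixes the absolute sense. A sigmatropic route to C7 from a primary allylic ester would have to rely on 1,2-induction from C8 alone.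

**C8 aldehyde.** Aldehyde 4 comes from the enyne ether 2 by anti-Markovnikov hydration, and 2 from (Z)-3-methylpent-2-en-4-yn-1-ol 1. Compound 1 already holds C8, C9, C10, C14, C1 and C2 with the Z C10=C1 geometry. No cuprate addition to an ynone is then needed; such additions to ketones are poorly stereoselective.

## Roads not taken

**Alternative 1: Grob fragmentation of a carvone-derived cis-eudesmanolide.** Here the ten-membered ring is not closed but released. A C5–C10 bond is added to the skeleton to give the cis-fused hydroxy mesylate A1. Forward, KOtBu deprotonates the C5 tertiary alcohol and the C5–C10 bond breaks antiperiplanar to the C1 mesylate, giving A2 with the Z C1=C10 alkene and a C5 ketone.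
- Merits: the ring is formed without any entropic penalty or dilution, the alkene geometry follows stereospecifically from the cis ring fusion, and the stereocentres are built on six-membered rings from the chiral pool. In reliability of ring formation this road is better than the chosen one.
- Weak points: A2 has the wrong oxidation pattern. The C5 ketone must be reduced to the 5S alcohol on a flexible ring, the C2 silyl ether must become the ketone, and the C11 methyl must become the methylene by enolate chemistry in the presence of an enone. Building A1, with its tertiary alcohol, cis fusion and equatorial mesylate, is long.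
- Comparison: the chosen plan accepts a less certain ring closure. Against that it sets a cyclisation product that already has the dienone and the acrylate, and it needs no strong base after the ring exists.

**Alternative 2: radical four-atom ring expansion of a cyclohexenone.** The cut forms C2–C3 and breaks C2–C7. Cyclohexenone A3 carries on C7 a side chain ending in the C3 vinyl iodide. Bu3SnH with AIBN generates the vinyl radical, which adds 6-exo to the C2 carbonyl; the alkoxy radical cleaves C2–C7 and the C7 radical takes hydrogen, giving A4.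
- Merits: both enone geometries are fixed by rings (C1=C10 by the cyclohexenone, C3=C4 by the six-membered transition state), the dienone appears directly, and a ring expansion needs no high dilution. In these respects it is as good as or better than the chosen plan.
- Weak points: addition of a vinyl radical to a ketone carbonyl is reversible and competes with direct reduction and with addition to the enone alkene. The alkoxy radical must cleave toward C7 and not revert. C7 is set by hydrogen transfer to a radical on a floppy ten-membered ring, with no element to control it. After A4, the acetonide and PMB groups must be removed, the lactone closed and methylenated beside a dienone, and the tiglate attached.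
- Comparison: the chosen plan sets C7 with an auxiliary before the ring exists and brings the methylene in early.

**Alternative 3: carbonylative Stille macrocyclisation with carbon monoxide as C2.** The cut is at C1–C2 and C2–C3. The open-chain iodide/stannane A5 is treated with Pd2(dba)3 and AsPh3 (zerovalent palladium) under carbon monoxide. Oxidative addition at the C1 iodide, CO insertion and coupling with the C3 stannane close the ring to A6, the C5 silyl ether of 33.
- Merits: this is the most convergent road. The lactone, tiglate and all four stereocentres are in place before cyclisation, the dienone is formed last, and only a desilylation follows. In endgame economy it is better than the chosen plan, which needs four steps after ring closure and depends on a face-selective epoxidation.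
- Weak points: both coupling partners are β,β-disubstituted alkenyl groups, and the direct, non-carbonylative coupling to a nine-membered ring competes. The α-methylene lactone is exposed to palladium and tin reagents. A5 needs four contiguous stereocentres on an open chain, each made separately. The final desilylation frees the cis γ-hydroxy enone under fluoride or acid.
- Comparison: the chosen plan has a simpler cyclisation substrate with two stereocentres, derives C5 and C6 in one directed operation, and avoids tin and CO at the macrocyclisation.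

Key step: step 17

Remark on numbering: ring atoms are C1–C10 (C2 the ketone, C5 the carbinol, C6 the lactone O-carbon, C8 the tiglate carbon), C11–C13 the acrylate/lactone carbons, C14 and C15 the methyls on C10 and C4.
Assumption: 1 is bought as the pure Z isomer; 4 is used crude and 23 is handled as a solution because of its volatility.

## Steps

Step 1
Reactants: 1 (2Z)-3-methylpent-2-en-4-yn-1-ol
Product: 2 1-methoxy-4-({[(2Z)-3-methylpent-2-en-4-yn-1-yl]oxy}methyl)benzene
Conditions: NaH, PMBCl, Bu4NI (cat.), THF/DMF, 0 °C → rt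
Reagents that add atoms: 4-methoxybenzyl chloride, COc1ccc(CCl)cc1
Why: Williamson ether synthesis on a primary allylic alkoxide; the PMB ether masks C2–OH through all basic and organometallic steps and can later be removed oxidatively beside a silyl ether.

Step 2
Reactants: 2 1-methoxy-4-({[(2Z)-3-methylpent-2-en-4-yn-1-yl]oxy}methyl)benzene
Product: 4 (3Z)-5-[(4-methoxyphenyl)methoxy]-3-methylpent-3-enal, via dicyclohexyl(dienyl)borane 3 (not isolated)
Conditions: Cy2BH (from BH3·SMe2, cyclohexene), THF, 0 °C; then H2O2, pH 7 phosphate buffer, 0 °C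
Reagents that add atoms: hydrogen peroxide, OO
Why: Anti-Markovnikov hydration of a terminal alkyne by hydroboration–oxidation: the bulky dialkylborane adds boron only to the terminal alkyne carbon (C8), and buffered oxidation gives the enol, which ketonises by α-protonation to the β,γ-unsaturated aldehyde with the Z C10=C1 alkene untouched.

Step 3
Reactants: 5 (4S)-4-benzyl-1,3-oxazolidin-2-one; 6 (2E)-but-2-enoyl chloride
Product: 8 (4S)-4-benzyl-3-[(2E)-but-2-enoyl]-1,3-oxazolidin-2-one, via lithium oxazolidinide 7 (not isolated)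
Conditions: n-BuLi, THF, −78 °C; then 6, −78 → 0 °C
Reagents that add atoms: none
Why: N-acylation of the lithiated oxazolidinone, the standard entry to Evans imides; low temperature avoids conjugate addition to the crotonyl group.

Step 4
Reactants: 8 (4S)-4-benzyl-3-[(2E)-but-2-enoyl]-1,3-oxazolidin-2-one; 4 (3Z)-5-[(4-methoxyphenyl)methoxy]-3-methylpent-3-enal
Product: 10 (4S)-4-benzyl-3-[(2S,3R,5Z)-2-ethenyl-3-hydroxy-7-[(4-methoxyphenyl)methoxy]-5-methylhept-5-enoyl]-1,3-oxazolidin-2-one, via dibutylboron dienolate 9 (not isolated)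
Conditions: Bu2BOTf, Et3N, CH2Cl2, −78 → 0 °C; then 4, −78 → 0 °C; H2O2, pH 7 buffer, MeOH
Reagents that add atoms: none
Why: Evans syn aldol reaction of a crotonyl imide: the Z boron dienolate reacts at its α-carbon through a chair Zimmerman–Traxler transition state on the face away from the benzyl group, setting C7 (2S) and C8 (3R) together with vinyl and hydroxyl syn, as the target requires. The crude aldehyde is added at −78 °C so that it cannot slip into conjugation.

Step 5
Reactants: 10 (4S)-4-benzyl-3-[(2S,3R,5Z)-2-ethenyl-3-hydroxy-7-[(4-methoxyphenyl)methoxy]-5-methylhept-5-enoyl]-1,3-oxazolidin-2-one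
Product: 11 (2S,3R,5Z)-2-ethenyl-3-hydroxy-N-methoxy-7-[(4-methoxyphenyl)methoxy]-N,5-dimethylhept-5-enamide
Conditions: MeNH(OMe)·HCl, AlMe3, CH2Cl2, −20 → 0 °C
Reagents that add atoms: N,O-dimethylhydroxylamine hydrochloride, CNOC.Cl
Why: Aluminium amide transamidation of a β-hydroxy imide to the Weinreb amide; the free hydroxyl assists delivery, the auxiliary is recovered, and the conditions do not enolise the α-vinyl centre.

Step 6
Reactants: 11 (2S,3R,5Z)-2-ethenyl-3-hydroxy-N-methoxy-7-[(4-methoxyphenyl)methoxy]-N,5-dimethylhept-5-enamide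
Product: 12 (2S,3R,5Z)-2-ethenyl-N-methoxy-7-[(4-methoxyphenyl)methoxy]-N,5-dimethyl-3-[(triethylsilyl)oxy]hept-5-enamide
Conditions: Et3SiOTf, 2,6-lutidine, CH2Cl2, −78 °C
Reagents that add atoms: triethylsilyl trifluoromethanesulfonate, CC[Si](CC)(CC)OS(=O)(=O)C(F)(F)F
Why: Silylation of the secondary C8 hydroxyl; the triethylsilyl ether blocks retro-aldol, lactonisation onto C12 and hemiketalisation with C2 until after ring closure, and comes off with buffered HF.

Step 7
Reactants: 12 (2S,3R,5Z)-2-ethenyl-N-methoxy-7-[(4-methoxyphenyl)methoxy]-N,5-dimethyl-3-[(triethylsilyl)oxy]hept-5-enamide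
Product: 13 (3S,4R,6Z)-3-ethenyl-8-[(4-methoxyphenyl)methoxy]-6-methyl-4-[(triethylsilyl)oxy]oct-6-en-2-one
Conditions: MeMgBr, THF, 0 °C
Reagents that add atoms: methylmagnesium bromide, C[Mg]Br
Why: Weinreb ketone synthesis: the chelated tetrahedral adduct stops at single addition, so C13 is attached to C11 as a methyl ketone.

Step 8
Reactants: 13 (3S,4R,6Z)-3-ethenyl-8-[(4-methoxyphenyl)methoxy]-6-methyl-4-[(triethylsilyl)oxy]oct-6-en-2-one
Product: 15 (3S,4R,6Z)-3-ethenyl-8-[(4-methoxyphenyl)methoxy]-6-methyl-4-[(triethylsilyl)oxy]octa-1,6-dien-2-yl trifluoromethanesulfonate, via potassium enolate 14 (not isolated)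
Conditions: KN(SiMe3)2, THF, −78 °C; then PhNTf2, −78 → 0 °C
Reagents that add atoms: N-phenylbis(trifluoromethanesulfonimide), O=S(=O)(N(c1ccccc1)S(=O)(=O)C(F)(F)F)C(F)(F)F
Why: Kinetic enolate triflation: the bulky amide base should deprotonate the unhindered methyl group and not the shielded C7–H, and O-sulfonylation fixes the C11=C13 alkene as a 1,1-disubstituted enol triflate.

Step 9
Reactants: 15 (3S,4R,6Z)-3-ethenyl-8-[(4-methoxyphenyl)methoxy]-6-methyl-4-[(triethylsilyl)oxy]octa-1,6-dien-2-yl trifluoromethanesulfonate
Product: 16 methyl (3R,4R,6Z)-3-ethenyl-8-[(4-methoxyphenyl)methoxy]-6-methyl-2-methylidene-4-[(triethylsilyl)oxy]oct-6-enoate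
Conditions: Pd(OAc)2 (5 mol%), PPh3, CO (1 atm), Et3N, MeOH/DMF, 40 °C
Reagents that add atoms: carbon monoxide, [C-]#[O+]; methanol, CO
Why: Palladium-catalysed methoxycarbonylation of an enol triflate (oxidative addition to zerovalent palladium formed in situ, CO insertion, methanolysis); it installs C12 and completes the acrylate with no base strong enough to touch C7. The descriptor at C7 changes from S to R by priority only.

Step 10
Reactants: 16 methyl (3R,4R,6Z)-3-ethenyl-8-[(4-methoxyphenyl)methoxy]-6-methyl-2-methylidene-4-[(triethylsilyl)oxy]oct-6-enoate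
Product: 17 methyl (3R,4R,6Z)-3-ethenyl-8-hydroxy-6-methyl-2-methylidene-4-[(triethylsilyl)oxy]oct-6-enoate
Conditions: DDQ, CH2Cl2/pH 7 buffer, 0 °C
Reagents that add atoms: none
Why: Oxidative PMB ether cleavage (benzylic hydride abstraction, then hydrolysis); the silyl ether, the acrylate and the isolated alkenes are inert to DDQ under buffered conditions.

Step 11
Reactants: 17 methyl (3R,4R,6Z)-3-ethenyl-8-hydroxy-6-methyl-2-methylidene-4-[(triethylsilyl)oxy]oct-6-enoate
Product: 18 methyl (3R,4R,6Z)-3-ethenyl-6-methyl-2-methylidene-8-oxo-4-[(triethylsilyl)oxy]oct-6-enoate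
Conditions: MnO2, CH2Cl2, rt
Reagents that add atoms: none
Why: Allylic alcohol oxidation with MnO2, a neutral heterogeneous oxidant that should keep the Z geometry of the β,β-disubstituted enal.

Step 12
Reactants: 19 prop-2-yn-1-ol
Product: 21 (2Z)-3-iodo-2-methylprop-2-en-1-ol, via alkenylmagnesium alkoxide 20 (not isolated)
Conditions: MeMgBr, CuI (10 mol%), THF, −10 °C → rt; then I2, −78 → 0 °C
Reagents that add atoms: methylmagnesium bromide, C[Mg]Br; iodine, II
Why: Copper-catalysed anti-carbomagnesiation of a propargylic alkoxide: methyl is delivered to C2 and magnesium ends on C3 cis to the CH2O group, so iodinolysis with retention gives the Z iodide. This is the geometry needed for C3=C4 (iodine, later C2, cis to the future C5).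

Step 13
Reactants: 21 (2Z)-3-iodo-2-methylprop-2-en-1-ol
Product: 22 (2Z)-3-iodo-2-methylprop-2-enal
Conditions: MnO2, CH2Cl2, rt
Reagents that add atoms: none
Why: Allylic oxidation with MnO2 under neutral conditions; the product is used promptly to avoid Z/E equilibration.

Step 14
Reactants: 22 (2Z)-3-iodo-2-methylprop-2-enal
Product: 23 (1Z)-1-iodo-2-methylbuta-1,3-diene
Conditions: Ph3PCH3Br, NaN(SiMe3)2, THF, 0 °C; then 22, −78 → 0 °C
Reagents that add atoms: methyltriphenylphosphonium bromide, C[P+](c1ccccc1)(c1ccccc1)c1ccccc1.[Br-]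
Why: Wittig methylenation with the non-stabilised ylide turns the aldehyde into the terminal C5=CH2 vinyl group without touching the iodoalkene geometry.

Step 15
Reactants: 18 methyl (3R,4R,6Z)-3-ethenyl-6-methyl-2-methylidene-8-oxo-4-[(triethylsilyl)oxy]oct-6-enoate; 23 (1Z)-1-iodo-2-methylbuta-1,3-diene
Product: 25 methyl (3R,4R,6Z,9Z)-3-ethenyl-8-hydroxy-6,10-dimethyl-2-methylidene-4-[(triethylsilyl)oxy]dodeca-6,9,11-trienoate (both C8 epimers of the chain, that is both C2 epimers of the skeleton), via dienylchromium dichloride 24 (not isolated)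
Conditions: CrCl2, NiCl2 (1 mol%), DMSO, rt
Reagents that add atoms: none
Why: Nozaki–Hiyama–Kishi reaction: nickel-catalysed formation of the alkenylchromium reagent with retention of the Z geometry and chemoselective 1,2-addition to the aldehyde, leaving ester, acrylate and silyl ether alone. The new carbinol centre need not be controlled because it is oxidised in the next step.

Step 16
Reactants: 25 methyl (3R,4R,6Z,9Z)-3-ethenyl-8-hydroxy-6,10-dimethyl-2-methylidene-4-[(triethylsilyl)oxy]dodeca-6,9,11-trienoate
Product: 26 methyl (3R,4R,6Z,9Z)-3-ethenyl-6,10-dimethyl-2-methylidene-8-oxo-4-[(triethylsilyl)oxy]dodeca-6,9,11-trienoate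
Conditions: Dess–Martin periodinane, NaHCO3, CH2Cl2, 0 °C
Reagents that add atoms: none
Why: Dess–Martin oxidation of a bis-allylic alcohol to the cross-conjugated dienone under buffered, non-basic conditions that should leave both Z alkenes and the C7 centre intact.

Step 17
Reactants: 26 methyl (3R,4R,6Z,9Z)-3-ethenyl-6,10-dimethyl-2-methylidene-8-oxo-4-[(triethylsilyl)oxy]dodeca-6,9,11-trienoate
Product: 27 methyl 2-[(1R,2Z,4Z,7Z,10R)-4,8-dimethyl-6-oxo-10-[(triethylsilyl)oxy]cyclodeca-2,4,7-trien-1-yl]prop-2-enoate
Conditions: (H2IMes)(PCy3)Cl2Ru=CHPh (second-generation Grubbs catalyst, 10 mol%), toluene (0.5 mM), 80 °C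
Reagents that add atoms: none
Why: Ring-closing olefin metathesis by the alkylidene/metallacyclobutane cycle: the ruthenium benzylidene exchanges onto the monosubstituted C7 vinyl group, the new alkylidene at C6 adds across the terminal C5=CH2 bond of the dienone and cycloreverts with loss of ethene, whose escape at 80 °C drives the closure. The closest known reaction type is ring-closing metathesis of an alkene onto the terminus of a conjugated diene to give medium-ring cis-cycloalkenes. One ring is closed, the ten-membered carbocycle, by end-to-end union of the chain termini with C5=C6 becoming endocyclic. No stereocentre is created; the only stereochemical element is the C5=C6 geometry, and a ten-membered ring that already holds two Z alkenes and a carbonyl (seven sp2 ring atoms) can accommodate only a cis alkene. The step needs site selectivity for the two monosubstituted alkenes; the 1,1-disubstituted acrylate, the two trisubstituted enone alkenes and the internal diene alkene are hindered and electron-poor and should not engage the catalyst. Cyclisation has to outrun intermolecular metathesis, which is addressed by high dilution and by the two Z enones, which bend the chain so that C5 and C6 face each other. The triethylsilyl ether keeps O8 from lactonising onto C12, from adding to C2 and from binding ruthenium.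

Step 18
Reactants: 27 methyl 2-[(1R,2Z,4Z,7Z,10R)-4,8-dimethyl-6-oxo-10-[(triethylsilyl)oxy]cyclodeca-2,4,7-trien-1-yl]prop-2-enoate
Product: 28 methyl 2-[(1R,2Z,4Z,7Z,10R)-10-hydroxy-4,8-dimethyl-6-oxocyclodeca-2,4,7-trien-1-yl]prop-2-enoate
Conditions: HF·pyridine, pyridine, THF, 0 °C
Reagents that add atoms: none
Why: Desilylation with buffered HF, chosen over basic fluoride so that the freed γ-hydroxy ester does not lactonise onto C12; the alcohol is taken on directly.

Step 19
Reactants: 28 methyl 2-[(1R,2Z,4Z,7Z,10R)-10-hydroxy-4,8-dimethyl-6-oxocyclodeca-2,4,7-trien-1-yl]prop-2-enoate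
Product: 29 methyl 2-[(1S,2Z,5Z,8R,9R,10R)-8-hydroxy-2,6-dimethyl-4-oxo-11-oxabicyclo[8.1.0]undeca-2,5-dien-9-yl]prop-2-enoate
Conditions: VO(acac)2 (10 mol%), t-BuOOH, CH2Cl2, 0 °C → rt
Reagents that add atoms: tert-butyl hydroperoxide, CC(C)(C)OO
Why: Hydroxyl-directed epoxidation of a homoallylic alcohol: the vanadium alkoxide of O8 delivers the peroxide oxygen to C5=C6 on the face where C8 lies. With H7 in the alkene plane (allylic strain against the cis substituent C4) this is the face anti to the acrylate arm and gives the (5S,6R) epoxide. The enone and acrylate alkenes are more electron-poor than C5=C6 and should not react with the electrophilic vanadium peroxide.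

Step 20
Reactants: 29 methyl 2-[(1S,2Z,5Z,8R,9R,10R)-8-hydroxy-2,6-dimethyl-4-oxo-11-oxabicyclo[8.1.0]undeca-2,5-dien-9-yl]prop-2-enoate; 30 (2E)-2-methylbut-2-enoic acid (tiglic acid)
Product: 32 (1S,2Z,5Z,8R,9R,10R)-9-(3-methoxy-3-oxoprop-1-en-2-yl)-2,6-dimethyl-4-oxo-11-oxabicyclo[8.1.0]undeca-2,5-dien-8-yl (2E)-2-methylbut-2-enoate, via mixed anhydride 31 (not isolated)
Conditions: 2,4,6-Cl3C6H2COCl, Et3N, THF, rt; then 29, DMAP, toluene, rt
Reagents that add atoms: none
Why: Yamaguchi esterification: tiglic acid is activated as the mixed 2,4,6-trichlorobenzoic anhydride and transferred by DMAP to the hindered secondary C8 hydroxyl faster than that hydroxyl can attack C12; the E tiglate geometry is not at risk.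

Step 21
Reactants: 32 (1S,2Z,5Z,8R,9R,10R)-9-(3-methoxy-3-oxoprop-1-en-2-yl)-2,6-dimethyl-4-oxo-11-oxabicyclo[8.1.0]undeca-2,5-dien-8-yl (2E)-2-methylbut-2-enoate
Product: 33 (3aR,4R,6Z,9Z,11S,11aS)-11-hydroxy-6,10-dimethyl-3-methylidene-2,8-dioxo-2,3,3a,4,5,8,11,11a-octahydrocyclodeca[b]furan-4-yl (2E)-2-methylbut-2-enoate
Conditions: CSA (0.2 equiv), CH2Cl2 with H2O (2 equiv), 0 °C → rt
Reagents that add atoms: water, O
Why: Acid-promoted epoxide-opening lactonisation: the carbonyl oxygen of the C12 ester attacks C6 of the protonated epoxide in a 5-exo anti opening from the face of the acrylate arm (inversion, 6R → 6S), while C5 keeps its oxygen and configuration (5S). Hydrolysis of the alkoxycarbenium centre at C12 releases methanol and leaves the fused α-methylene lactone. Attack at C5 would need a six-membered transition state at a carbon whose cationic character is disfavoured by the adjoining enone.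

## Compound list

1 | (2Z)-3-methylpent-2-en-4-yn-1-ol | C#C/C(C)=C\CO | starting material
2 | 1-methoxy-4-({[(2Z)-3-methylpent-2-en-4-yn-1-yl]oxy}methyl)benzene | C#C/C(C)=C\COCc1ccc(OC)cc1 | intermediate
3 | dicyclohexyl[(1E,3Z)-5-[(4-methoxyphenyl)methoxy]-3-methylpenta-1,3-dien-1-yl]borane | B(/C=C/C(C)=C\COCc1ccc(OC)cc1)(C2CCCCC2)C3CCCCC3 | intermediate
4 | (3Z)-5-[(4-methoxyphenyl)methoxy]-3-methylpent-3-enal | O=CC/C(C)=C\COCc1ccc(OC)cc1 | intermediate
5 | (4S)-4-benzyl-1,3-oxazolidin-2-one | O=C1N[C@@H](Cc2ccccc2)CO1 | starting material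
6 | (2E)-but-2-enoyl chloride | C/C=C/C(Cl)=O | starting material
7 | lithium (4S)-4-benzyl-2-oxo-1,3-oxazolidin-3-ide | [Li+].O=C1[N-][C@@H](Cc2ccccc2)CO1 | intermediate
8 | (4S)-4-benzyl-3-[(2E)-but-2-enoyl]-1,3-oxazolidin-2-one | C/C=C/C(=O)N1C(=O)OC[C@@H]1Cc1ccccc1 | intermediate
9 | (4S)-4-benzyl-3-[(1Z)-1-[(dibutylboranyl)oxy]buta-1,3-dien-1-yl]-1,3-oxazolidin-2-one | C=C/C=C(\OB(CCCC)CCCC)N1C(=O)OC[C@@H]1Cc1ccccc1 | intermediate
10 | (4S)-4-benzyl-3-[(2S,3R,5Z)-2-ethenyl-3-hydroxy-7-[(4-methoxyphenyl)methoxy]-5-methylhept-5-enoyl]-1,3-oxazolidin-2-one | C=C[C@@H]([C@H](O)C/C(C)=C\COCc1ccc(OC)cc1)C(=O)N1C(=O)OC[C@@H]1Cc1ccccc1 | intermediate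
11 | (2S,3R,5Z)-2-ethenyl-3-hydroxy-N-methoxy-7-[(4-methoxyphenyl)methoxy]-N,5-dimethylhept-5-enamide | C=C[C@@H]([C@H](O)C/C(C)=C\COCc1ccc(OC)cc1)C(=O)N(C)OC | intermediate
12 | (2S,3R,5Z)-2-ethenyl-N-methoxy-7-[(4-methoxyphenyl)methoxy]-N,5-dimethyl-3-[(triethylsilyl)oxy]hept-5-enamide | C=C[C@@H]([C@H](O[Si](CC)(CC)CC)C/C(C)=C\COCc1ccc(OC)cc1)C(=O)N(C)OC | intermediate
13 | (3S,4R,6Z)-3-ethenyl-8-[(4-methoxyphenyl)methoxy]-6-methyl-4-[(triethylsilyl)oxy]oct-6-en-2-one | C=C[C@@H]([C@H](O[Si](CC)(CC)CC)C/C(C)=C\COCc1ccc(OC)cc1)C(C)=O | intermediate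
14 | potassium (3S,4R,6Z)-3-ethenyl-8-[(4-methoxyphenyl)methoxy]-6-methyl-4-[(triethylsilyl)oxy]octa-1,6-dien-2-olate | [K+].C=C[C@@H]([C@H](O[Si](CC)(CC)CC)C/C(C)=C\COCc1ccc(OC)cc1)C(=C)[O-] | intermediate
15 | (3S,4R,6Z)-3-ethenyl-8-[(4-methoxyphenyl)methoxy]-6-methyl-4-[(triethylsilyl)oxy]octa-1,6-dien-2-yl trifluoromethanesulfonate | C=C[C@@H]([C@H](O[Si](CC)(CC)CC)C/C(C)=C\COCc1ccc(OC)cc1)C(=C)OS(=O)(=O)C(F)(F)F | intermediate
16 | methyl (3R,4R,6Z)-3-ethenyl-8-[(4-methoxyphenyl)methoxy]-6-methyl-2-methylidene-4-[(triethylsilyl)oxy]oct-6-enoate | C=C[C@@H]([C@H](O[Si](CC)(CC)CC)C/C(C)=C\COCc1ccc(OC)cc1)C(=C)C(=O)OC | intermediate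
17 | methyl (3R,4R,6Z)-3-ethenyl-8-hydroxy-6-methyl-2-methylidene-4-[(triethylsilyl)oxy]oct-6-enoate | C=C[C@@H]([C@H](O[Si](CC)(CC)CC)C/C(C)=C\CO)C(=C)C(=O)OC | intermediate
18 | methyl (3R,4R,6Z)-3-ethenyl-6-methyl-2-methylidene-8-oxo-4-[(triethylsilyl)oxy]oct-6-enoate | C=C[C@@H]([C@H](O[Si](CC)(CC)CC)C/C(C)=C\C=O)C(=C)C(=O)OC | intermediate
19 | prop-2-yn-1-ol | C#CCO | starting material
20 | bromo[(1Z)-3-(bromomagnesiooxy)-2-methylprop-1-en-1-yl]magnesium | Br[Mg]/C=C(/C)CO[Mg]Br | intermediate
21 | (2Z)-3-iodo-2-methylprop-2-en-1-ol | OC/C(C)=C\I | intermediate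
22 | (2Z)-3-iodo-2-methylprop-2-enal | O=C/C(C)=C\I | intermediate
23 | (1Z)-1-iodo-2-methylbuta-1,3-diene | C=C/C(C)=C\I | intermediate
24 | dichloro[(1Z)-2-methylbuta-1,3-dien-1-yl]chromium | C=C/C(C)=C\[Cr](Cl)Cl | intermediate
25 | methyl (3R,4R,6Z,9Z)-3-ethenyl-8-hydroxy-6,10-dimethyl-2-methylidene-4-[(triethylsilyl)oxy]dodeca-6,9,11-trienoate (both C8 epimers) | C=C[C@@H]([C@H](O[Si](CC)(CC)CC)C/C(C)=C\C(O)/C=C(/C)C=C)C(=C)C(=O)OC | intermediate
26 | methyl (3R,4R,6Z,9Z)-3-ethenyl-6,10-dimethyl-2-methylidene-8-oxo-4-[(triethylsilyl)oxy]dodeca-6,9,11-trienoate | C=C[C@@H]([C@H](O[Si](CC)(CC)CC)C/C(C)=C\C(=O)/C=C(/C)C=C)C(=C)C(=O)OC | intermediate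
27 | methyl 2-[(1R,2Z,4Z,7Z,10R)-4,8-dimethyl-6-oxo-10-[(triethylsilyl)oxy]cyclodeca-2,4,7-trien-1-yl]prop-2-enoate | C1/C(C)=C\C(=O)/C=C(/C)\C=C/[C@H](C(=C)C(=O)OC)[C@@H]1O[Si](CC)(CC)CC | intermediate
28 | methyl 2-[(1R,2Z,4Z,7Z,10R)-10-hydroxy-4,8-dimethyl-6-oxocyclodeca-2,4,7-trien-1-yl]prop-2-enoate | C1/C(C)=C\C(=O)/C=C(/C)\C=C/[C@H](C(=C)C(=O)OC)[C@@H]1O | intermediate
29 | methyl 2-[(1S,2Z,5Z,8R,9R,10R)-8-hydroxy-2,6-dimethyl-4-oxo-11-oxabicyclo[8.1.0]undeca-2,5-dien-9-yl]prop-2-enoate | C=C(C(=O)OC)[C@@H]1[C@H](O)C/C(C)=C\C(=O)/C=C(/C)[C@@H]2O[C@@H]21 | intermediate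
30 | (2E)-2-methylbut-2-enoic acid (tiglic acid) | C/C=C(\C)C(=O)O | starting material
31 | (2E)-2-methylbut-2-enoic 2,4,6-trichlorobenzoic anhydride | C/C=C(\C)C(=O)OC(=O)c1c(Cl)cc(Cl)cc1Cl | intermediate
32 | (1S,2Z,5Z,8R,9R,10R)-9-(3-methoxy-3-oxoprop-1-en-2-yl)-2,6-dimethyl-4-oxo-11-oxabicyclo[8.1.0]undeca-2,5-dien-8-yl (2E)-2-methylbut-2-enoate | C=C(C(=O)OC)[C@@H]1[C@H](OC(=O)/C(C)=C/C)C/C(C)=C\C(=O)/C=C(/C)[C@@H]2O[C@@H]21 | intermediate
33 | (3aR,4R,6Z,9Z,11S,11aS)-11-hydroxy-6,10-dimethyl-3-methylidene-2,8-dioxo-2,3,3a,4,5,8,11,11a-octahydrocyclodeca[b]furan-4-yl (2E)-2-methylbut-2-enoate | C=C1C(=O)O[C@H]2[C@H]1[C@H](OC(=O)/C(C)=C/C)C/C(C)=C\C(=O)/C=C(/C)[C@@H]2O | target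

## Step count and risks

Total: 21 steps. Longest linear sequence: 17 steps (1 → 33 through steps 1, 2, 4–11 and 15–21). Steps 12–14 make the iodo diene and step 3 the imide.

Least certain steps:

**Step 17 (key step).** Intermolecular metathesis may outrun closure of the strained ring. The vinylcarbene formed at the diene terminus may turn over slowly. The cis dienone of 26 may drift reversibly into a 2H-pyran by oxa-6π closure, and ruthenium hydrides may isomerise the skipped diene at C7. Fallback: the ring is closed one step earlier, on the carbinol 25, whose sp3 C2 removes the cross-conjugation and the electrocyclisation channel and makes the chain more flexible. Ring-closing metathesis of 25 with the same catalyst would give the cyclic trienol methyl 2-[(1R,2Z,4Z,7Z,10R)-6-hydroxy-4,8-dimethyl-10-[(triethylsilyl)oxy]cyclodeca-2,4,7-trien-1-yl]prop-2-enoate F1, and Dess–Martin oxidation of F1 returns to 27.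

**Step 2.** The β,γ-unsaturated aldehyde may slip into conjugation during the oxidative work-up of the alkenylborane, or on storage. Fallback from 2: semihydrogenation over Pd/CaCO3–Pb(OAc)2 (Lindlar catalyst) with quinoline gives the diene 1-methoxy-4-({[(2Z)-3-methylpenta-2,4-dien-1-yl]oxy}methyl)benzene F2. Hydroboration of its terminal vinyl group with 9-BBN and NaOH/H2O2 oxidation gives the stable homoallylic alcohol (3Z)-5-[(4-methoxyphenyl)methoxy]-3-methylpent-3-en-1-ol F3. Buffered Dess–Martin oxidation of F3 immediately before the aldol returns to 4.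

**Step 8.** Deprotonation may occur at C7 instead of the methyl group, which would erode the C7 configuration, move the vinyl group into conjugation or expel the β-silyloxy group. Fallback from 12, avoiding any ketone enolate: i-Bu2AlH at −78 °C gives the aldehyde (2S,3R,5Z)-2-ethenyl-7-[(4-methoxyphenyl)methoxy]-5-methyl-3-[(triethylsilyl)oxy]hept-5-enal F4. Colvin homologation (Me3SiCHN2, n-BuLi, −78 °C → rt) gives the alkyne triethyl{[(3R,4R,6Z)-3-ethenyl-8-[(4-methoxyphenyl)methoxy]-6-methyloct-6-en-1-yn-4-yl]oxy}silane F5. Branch-selective palladium-catalysed methoxycarbonylation of the terminal alkyne (Pd(OAc)2, 2-(diphenylphosphino)pyridine, MeSO3H cat., CO, MeOH) returns to 16.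

**Step 19.** Facial selectivity may be poor if the ring conformation keeps the vanadium alkoxide from the required face. Oxidation may stray to the C10=C1 alkene, which is also homoallylic to O8. The hydroxyl may be tied up as a hemiketal with C2. Fallback from 28, replacing substrate direction by catalyst control: Yamaguchi esterification with 30 gives the tiglate (1R,2R,3Z,5Z,8Z)-2-(3-methoxy-3-oxoprop-1-en-2-yl)-5,9-dimethyl-7-oxocyclodeca-3,5,8-trien-1-yl (2E)-2-methylbut-2-enoate F6. Its C5=C6 bond is a cis-disubstituted alkene conjugated to a second alkene, the preferred substrate class of the Jacobsen–Katsuki epoxidation. The enantiomer of (salen)MnCl (N,N'-bis(3,5-di-tert-butylsalicylidene)-1,2-cyclohexanediamine manganese chloride, trivalent manganese) that gives the (5S,6R) epoxide, used with NaOCl and 4-phenylpyridine N-oxide, returns to 32.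

**Step 21.** The C2 carbonyl oxygen may compete for the epoxide at C5 (leading to a furan), the product's cis γ-hydroxy enone may dehydrate, or the methyl ester may participate too slowly under acid mild enough to avoid both. Fallback from 32: Me3SnOH in 1,2-dichloroethane cleaves the methyl ester selectively over the hindered tiglate to give the acid 2-[(1S,2Z,5Z,8R,9R,10R)-2,6-dimethyl-8-{[(2E)-2-methylbut-2-enoyl]oxy}-4-oxo-11-oxabicyclo[8.1.0]undeca-2,5-dien-9-yl]prop-2-enoic acid F7. The free carboxylic acid should open the epoxide at C6 on standing or with pyridinium p-toluenesulfonate, returning to 33 under much weaker acid.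

## Further compounds

F1 | step 17 | methyl 2-[(1R,2Z,4Z,7Z,10R)-6-hydroxy-4,8-dimethyl-10-[(triethylsilyl)oxy]cyclodeca-2,4,7-trien-1-yl]prop-2-enoate (both C6 epimers) | C1/C(C)=C\C(O)/C=C(/C)\C=C/[C@H](C(=C)C(=O)OC)[C@@H]1O[Si](CC)(CC)CC
F2 | step 2 | 1-methoxy-4-({[(2Z)-3-methylpenta-2,4-dien-1-yl]oxy}methyl)benzene | C=C/C(C)=C\COCc1ccc(OC)cc1
F3 | step 2 | (3Z)-5-[(4-methoxyphenyl)methoxy]-3-methylpent-3-en-1-ol | OCC/C(C)=C\COCc1ccc(OC)cc1
F4 | step 8 | (2S,3R,5Z)-2-ethenyl-7-[(4-methoxyphenyl)methoxy]-5-methyl-3-[(triethylsilyl)oxy]hept-5-enal | C=C[C@@H]([C@H](O[Si](CC)(CC)CC)C/C(C)=C\COCc1ccc(OC)cc1)C=O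
F5 | step 8 | triethyl{[(3R,4R,6Z)-3-ethenyl-8-[(4-methoxyphenyl)methoxy]-6-methyloct-6-en-1-yn-4-yl]oxy}silane | C=C[C@@H]([C@H](O[Si](CC)(CC)CC)C/C(C)=C\COCc1ccc(OC)cc1)C#C
F6 | step 19 | (1R,2R,3Z,5Z,8Z)-2-(3-methoxy-3-oxoprop-1-en-2-yl)-5,9-dimethyl-7-oxocyclodeca-3,5,8-trien-1-yl (2E)-2-methylbut-2-enoate | C1/C(C)=C\C(=O)/C=C(/C)\C=C/[C@H](C(=C)C(=O)OC)[C@@H]1OC(=O)/C(C)=C/C
F7 | step 21 | 2-[(1S,2Z,5Z,8R,9R,10R)-2,6-dimethyl-8-{[(2E)-2-methylbut-2-enoyl]oxy}-4-oxo-11-oxabicyclo[8.1.0]undeca-2,5-dien-9-yl]prop-2-enoic acid | C=C(C(=O)O)[C@@H]1[C@H](OC(=O)/C(C)=C/C)C/C(C)=C\C(=O)/C=C(/C)[C@@H]2O[C@@H]21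
A1 | alternative 1 | cis-fused eudesmanolide with C5 tertiary hydroxyl, C1 mesylate, C2 tert-butyldimethylsilyl ether, C8 triethylsilyl ether and C11 methyl | C[C@@H]1C(=O)O[C@H]2[C@H]1[C@H](O[Si](CC)(CC)CC)C[C@@]3(C)[C@@H](OS(C)(=O)=O)[C@H](O[Si](C)(C)C(C)(C)C)C=C(C)[C@@]23O
A2 | alternative 1 | ten-membered Z,Z-diene lactone with C5 ketone, C2 tert-butyldimethylsilyl ether, C8 triethylsilyl ether and C11 methyl | C[C@@H]1C(=O)O[C@H]2[C@H]1[C@H](O[Si](CC)(CC)CC)C/C(C)=C\[C@H](O[Si](C)(C)C(C)(C)C)/C=C(/C)C2=O
A3 | alternative 2 | 4-methyl-2-oxocyclohex-3-enyl acetate ester with quaternary C7 carrying the C5/C6 acetonide side chain that ends in the C3 (Z)-vinyl iodide, C8 4-methoxybenzyl ether | COC(=O)C[C@@]1(C(=O)C=C(C)C[C@H]1OCc2ccc(OC)cc2)[C@@H]3OC(C)(C)O[C@H]3/C(C)=C\I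
A4 | alternative 2 | ten-membered Z,Z-dienone with C5/C6 acetonide, C7 acetate arm and C8 4-methoxybenzyl ether | COC(=O)C[C@@H]1[C@H](OCc3ccc(OC)cc3)C/C(C)=C\C(=O)/C=C(/C)[C@@H]2OC(C)(C)O[C@@H]12
A5 | alternative 3 | open-chain α-methylene lactone with C1 (Z)-vinyl iodide, C3 (Z)-tributylstannyl alkene, C5 tert-butyldimethylsilyl ether and C8 tiglate | C=C1C(=O)O[C@H]([C@@H](O[Si](C)(C)C(C)(C)C)/C(C)=C\[Sn](CCCC)(CCCC)CCCC)[C@H]1[C@H](OC(=O)/C(C)=C/C)C/C(C)=C\I
A6 | alternative 3 | C5 tert-butyldimethylsilyl ether of 33 | C=C1C(=O)O[C@H]2[C@H]1[C@H](OC(=O)/C(C)=C/C)C/C(C)=C\C(=O)/C=C(/C)[C@@H]2O[Si](C)(C)C(C)(C)C
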